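The chain C4(=O)–C3–C3''–C4''(=O), which runs from ring C of unit 1 (7-methoxy half) into ring C of unit 2 (5,7-dihydroxy half), is a 1,4-diketone. It is cut at C3–C4 as a Stetter retron. A carbene converts the formyl carbon (future C4) into an acyl anion that adds to C3 of the exocyclic enone C3=C3''–C4''=O. This single operation forms C3–C4, closes ring C of unit 1 and creates C3 and C3''. The precursor is an enantiopure (E)-3-alkylidene flavanone of unit 2 that holds the 2-formylaryl ether through C2–O1. All four phenols are benzyl ethers, so neutral hydrogenolysis ends the route.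

Key step: step 13

Remarks on the chemistry
- Locants: unprimed atoms belong to unit 1 and double-primed atoms to unit 2. The target SMILES reads (2R,3S,2''R,3''S), so both flavanone units are 2,3-trans.
- Face of protonation: a proton reaching C3'' from the face remote from the C2'' aryl group would push C3 onto the aryl face and give the 2'',3''-cis isomer. The trans centre needs proton delivery on the aryl-bearing face, or equilibration. Suprafacial addition across the E alkene provides exactly this, so the E geometry is part of the design.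
- C2 and C2'' cannot be repaired once they are lost. Between their creation and the key step no alkoxide, hydroxide or secondary amine is used. Such bases would racemise the α-aryl-α-aryloxy aldehyde, open the flavanone to its chalcone, or start an aldol closure onto the ortho formyl group.
- O5 of unit 1 is carried as a benzyl ether, not a methyl ether. No Lewis acid then meets the finished biflavanone, whose C2–O1 bond is p-methoxybenzylic and whose 1,4-diketone could cyclise to a furan under acid.
- Assumption: the sense of induction in steps 3 and 9 follows the usual models for aryl ketones and cyclic enones. Both antipodes of each catalyst are commercial.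

Step 1
Reactants: 1 2-hydroxy-4,6-dimethoxybenzaldehyde
Product: 2 2,6-dihydroxy-4-methoxybenzaldehyde
Conditions: AlCl3 (3 equiv), CH2Cl2, 0 → 40 °C; cold 1 M HCl
Reagents that add atoms: none
Why: Chelation-directed aryl methyl ether cleavage: aluminium bridges the formyl oxygen and a flanking oxygen, so chloride dealkylates only the methoxy group ortho to the formyl group, while the para methoxy group cannot chelate and stays.

Step 2
Reactants: 2 2,6-dihydroxy-4-methoxybenzaldehyde
Product: 3 2-(benzyloxy)-6-hydroxy-4-methoxybenzaldehyde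
Conditions: BnBr (1.0 equiv), K2CO3 (1.1 equiv), acetone, 56 °C
Reagents that add atoms: benzyl bromide, BrCc1ccccc1
Why: Williamson ether synthesis on a symmetric bis-phenol: once one oxygen is benzylated the remaining hydroxyl is locked in a hydrogen bond to the formyl oxygen and is far less nucleophilic, so one equivalent of bromide should stop at the monoether.

Step 3
Reactants: 4 ethyl 4-methoxybenzoylformate
Product: 5 ethyl (R)-4-methoxymandelate
Conditions: RuCl[(S,S)-TsDPEN](p-cymene) (0.5 mol %), HCO2H/Et3N 5:2, 25 °C
Reagents that add atoms: none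
Why: Noyori asymmetric transfer hydrogenation of an aryl α-keto ester: the CH–π contact between the anisyl ring and the cymene ligand of the (S,S) catalyst fixes the hydride face and sets the carbinol centre as R.

Step 4
Reactants: 3 2-(benzyloxy)-6-hydroxy-4-methoxybenzaldehyde; 5 ethyl (R)-4-methoxymandelate
Product: 6 ethyl (S)-2-[3-(benzyloxy)-2-formyl-5-methoxyphenoxy]-2-(4-methoxyphenyl)acetate
Conditions: PPh3 (1.3 equiv), DIAD (1.3 equiv), toluene, 0 → 23 °C
Reagents that add atoms: none
Why: Mitsunobu etherification: the acidic, chelated phenol displaces the alkoxyphosphonium group by SN2 with inversion (R to S, which is the spatial arrangement of C2 in the target), the neighbouring ester and the non-polar solvent holding back ionisation of the p-methoxybenzylic carbon.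

Step 5
Reactants: 6 ethyl (S)-2-[3-(benzyloxy)-2-formyl-5-methoxyphenoxy]-2-(4-methoxyphenyl)acetate
Product: 7 (S)-2-[3-(benzyloxy)-2-(hydroxymethyl)-5-methoxyphenoxy]-2-(4-methoxyphenyl)ethan-1-ol
Conditions: i-Bu2AlH (4.5 equiv), CH2Cl2, −78 → 0 °C; aq. potassium sodium tartrate
Reagents that add atoms: none
Why: Exhaustive hydride reduction with the non-basic i-Bu2AlH takes ester and formyl group to the alcohols together, which removes any need for an acetal on the very electron-rich aldehyde and leaves the C2 centre, no longer α to a carbonyl group, untouched.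

Step 6
Reactants: 7 (S)-2-[3-(benzyloxy)-2-(hydroxymethyl)-5-methoxyphenoxy]-2-(4-methoxyphenyl)ethan-1-ol
Product: 8 2-(benzyloxy)-4-methoxy-6-[(1S)-1-(4-methoxyphenyl)-2-oxoethoxy]benzaldehyde (dialdehyde)
Conditions: Dess–Martin periodinane (2.5 equiv), CH2Cl2, 0 → 23 °C; cold aq. Na2S2O3/NaHCO3 wash, no chromatography, used the same day
Reagents that add atoms: none
Why: Dess–Martin oxidation brings both primary alcohols to the aldehyde level in a base-free medium, the condition under which the enolisable α-aryl-α-aryloxy aldehyde should keep its configuration.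

Step 7
Reactants: 9 2,4,6-trihydroxyacetophenone
Product: 10 1-[2,4-bis(benzyloxy)-6-hydroxyphenyl]ethan-1-one
Conditions: BnBr (2.1 equiv), K2CO3 (2.2 equiv), DMF, 60 °C
Reagents that add atoms: benzyl bromide, BrCc1ccccc1
Why: Williamson ether synthesis in which the para hydroxyl and one ortho hydroxyl react, while the last one, locked in a hydrogen bond to the acetyl oxygen, is left for the ring closure.

Step 8
Reactants: 10 1-[2,4-bis(benzyloxy)-6-hydroxyphenyl]ethan-1-one
Product: 12 5,7-bis(benzyloxy)-4H-chromen-4-one, via enaminone 11 (not isolated)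
Conditions: Me2NCH(OMe)2 (3 equiv), toluene, 100 °C; evaporate; conc. HCl, CH2Cl2, 40 °C
Reagents that add atoms: N,N-dimethylformamide dimethyl acetal, COC(OC)N(C)C
Why: Enaminone route to chromones: the amide acetal condenses with the methyl ketone, and acid then lets the phenol add to the β-carbon and expel dimethylamine, which supplies C2'' as an unsubstituted enone carbon.

Step 9
Reactants: 12 5,7-bis(benzyloxy)-4H-chromen-4-one; 13 [4-(benzyloxy)phenyl]boronic acid
Product: 14 (R)-5,7-bis(benzyloxy)-2-[4-(benzyloxy)phenyl]chroman-4-one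
Conditions: [Rh(OH)(cod)]2 (1.5 mol %), (R)-6,6'-dimethoxy-2,2'-bis[bis(3,4,5-trifluorophenyl)phosphino]-1,1'-biphenyl (3.3 mol %), 13 (2 equiv), toluene/H2O, 30 °C
Reagents that add atoms: none
Why: Hayashi–Miyaura rhodium-catalysed asymmetric 1,4-addition of an arylboronic acid to a chromone: the aryl–rhodium species held by the (R)-bisphosphine inserts the enone on one face and sets C2'' as R, and the neutral medium avoids the flavanone–chalcone equilibrium that erodes base-mediated cyclisations.

Step 10
Reactants: 14 (R)-5,7-bis(benzyloxy)-2-[4-(benzyloxy)phenyl]chroman-4-one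
Product: 15 (R)-5,7-bis(benzyloxy)-2-[4-(benzyloxy)phenyl]-4-(trimethylsilyloxy)-2H-chromene
Conditions: TMSOTf (1.3 equiv), Et3N (2 equiv), CH2Cl2, 0 °C, dark
Reagents that add atoms: trimethylsilyl trifluoromethanesulfonate, C[Si](C)(C)OS(=O)(=O)C(F)(F)F
Why: Soft enolisation with silyl triflate and tertiary amine gives the silyl enol ether without a free enolate, so β-elimination of the ring aryloxide cannot start and C2'' is kept, the 2H-chromene being stored cold and dark to exclude electrocyclic ring opening.

Step 11
Reactants: 8 dialdehyde; 15 (R)-5,7-bis(benzyloxy)-2-[4-(benzyloxy)phenyl]-4-(trimethylsilyloxy)-2H-chromene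
Product: 16 (2R,3S)-5,7-bis(benzyloxy)-2-[4-(benzyloxy)phenyl]-3-{(2S)-2-[3-(benzyloxy)-2-formyl-5-methoxyphenoxy]-1-hydroxy-2-(4-methoxyphenyl)ethyl}chroman-4-one (both carbinol epimers)
Conditions: BF3·OEt2 (2.2 equiv), CH2Cl2, −78 °C; pH 7 buffer
Reagents that add atoms: none
Why: Mukaiyama aldol addition: under BF3 the aliphatic formyl group is far more electrophilic than the doubly ortho-substituted, vinylogous-ester-like aryl formyl group, no base is present to enolise C2, attack anti to the C2'' aryl group gives the 2'',3''-trans adduct, and the carbinol centre, formed unselectively, is erased in step 12.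

Step 12
Reactants: 16 aldol adduct
Product: 18 (2S,3E)-5,7-bis(benzyloxy)-2-[4-(benzyloxy)phenyl]-3-{(2R)-2-[3-(benzyloxy)-2-formyl-5-methoxyphenoxy]-2-(4-methoxyphenyl)ethylidene}chroman-4-one, via mesylate 17 (not isolated)
Conditions: MsCl (1.5 equiv), Et3N (4 equiv), CH2Cl2, −20 → 23 °C
Reagents that add atoms: none
Why: Mesylation followed by E1cB elimination: from the transient enolate the mesylate leaves much faster than the ring aryloxide, the weak amine base leaves C2–H alone, and the E alkene (side chain turned away from the C4'' oxygen, C2'' aryl group pseudoaxial) is the favoured geometry, as in 3-benzylidene flavanones.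

Step 13
Reactants: 18 (E)-3-alkylidene flavanone carrying the 2-formylaryl ether
Product: 20 (2R,3S,2''R,3''S)-5,5'',7''-tris(benzyloxy)-2''-[4-(benzyloxy)phenyl]-7-methoxy-2-(4-methoxyphenyl)-[3,3''-bichromane]-4,4''-dione, via Breslow enaminol 19 (not isolated)
Conditions: 2-(pentafluorophenyl)-6,7-dihydro-5H-pyrrolo[2,1-c][1,2,4]triazol-2-ium tetrafluoroborate (20 mol %), KN(SiMe3)2 (18 mol %), toluene, 23 °C, HN(SiMe3)2 stripped in vacuo; then 18, toluene, 23 → 40 °C
Reagents that add atoms: none
Why: The carbene adds to the formyl carbon (future C4) and a proton shift gives the Breslow enaminol 19, whose nucleophilic carbon attacks C3, the β-carbon of the enone C3=C3''–C4''=O; the hydroxyl proton then passes to C3'' of the unit 2 enolate and loss of the carbene restores the C4 ketone. The closest known reaction type is the intramolecular Stetter reaction of O-tethered salicylaldehydes to chroman-4-ones, which covers α,β-disubstituted acceptors such as exocyclic alkylidene ketones and tethers that already hold a stereocentre. Ring C of unit 1 (O1, C2, C3, C4, C4a, C8a) closes in the 6-exo-trig mode, the alternative attack on C4''=O being an eight-membered closure. C3 is controlled by C2: allylic 1,3-strain against C2'' keeps C2–H in the alkene plane, so O1 and the anisyl group lie on opposite faces, the short tether reaches C3 only from the O1 face, and the new C3–C4 bond forms anti to the anisyl group (2,3-trans, 3S). C3'' is controlled by the E geometry and the internal proton transfer, because suprafacial addition of acyl carbon and proton across the E alkene gives 3''S, trans to the C2'' aryl group, and since C3 and C3'' are both α to ketones any cis material can still drain into the diequatorial trans,trans isomer by enolisation. The step needs conjugate addition to outrun deprotonation at C2–H and β-elimination of O1'' from the enolate, which is secured by a slim, weakly basic, achiral N-pentafluorophenyl carbene used without excess base (no mismatched catalyst pairing), by the fast internal proton transfer and by the absence of any free phenol.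

Step 14
Reactants: 20 tetrabenzyl biflavanone
Product: 21 CNP0279849.2, (2R,3S,2''R,3''S)-5,5'',7''-trihydroxy-2''-(4-hydroxyphenyl)-7-methoxy-2-(4-methoxyphenyl)-[3,3''-bichromane]-4,4''-dione
Conditions: H2 (1 atm), 10% Pd/C, THF/MeOH, 23 °C
Reagents that add atoms: none
Why: Catalytic hydrogenolysis cleaves the four aryl benzyl ethers in a neutral medium in which the two methyl ethers, the 1,4-diketone and the enolisable centres C3 and C3'' are not affected, and in which the cyclic C2–O1 and C2''–O1'' bonds of flavanones normally survive.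

Compound list
1 | 2-hydroxy-4,6-dimethoxybenzaldehyde | COc1cc(O)c(C=O)c(OC)c1 | starting material
2 | 2,6-dihydroxy-4-methoxybenzaldehyde | COc1cc(O)c(C=O)c(O)c1 | intermediate
3 | 2-(benzyloxy)-6-hydroxy-4-methoxybenzaldehyde | COc1cc(O)c(C=O)c(OCc2ccccc2)c1 | intermediate
4 | ethyl 4-methoxybenzoylformate | CCOC(=O)C(=O)c1ccc(OC)cc1 | starting material
5 | ethyl (R)-4-methoxymandelate | COc1ccc([C@@H](O)C(=O)OCC)cc1 | intermediate
6 | ethyl (S)-2-[3-(benzyloxy)-2-formyl-5-methoxyphenoxy]-2-(4-methoxyphenyl)acetate | COc1ccc([C@H](Oc2cc(OC)cc(OCc3ccccc3)c2C=O)C(=O)OCC)cc1 | intermediate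
7 | (S)-2-[3-(benzyloxy)-2-(hydroxymethyl)-5-methoxyphenoxy]-2-(4-methoxyphenyl)ethan-1-ol | COc1ccc([C@H](Oc2cc(OC)cc(OCc3ccccc3)c2CO)CO)cc1 | intermediate
8 | 2-(benzyloxy)-4-methoxy-6-[(1S)-1-(4-methoxyphenyl)-2-oxoethoxy]benzaldehyde | COc1ccc([C@H](Oc2cc(OC)cc(OCc3ccccc3)c2C=O)C=O)cc1 | intermediate
9 | 2,4,6-trihydroxyacetophenone | CC(=O)c1c(O)cc(O)cc1O | starting material
10 | 1-[2,4-bis(benzyloxy)-6-hydroxyphenyl]ethan-1-one | CC(=O)c1c(O)cc(OCc2ccccc2)cc1OCc1ccccc1 | intermediate
11 | (E)-1-[2,4-bis(benzyloxy)-6-hydroxyphenyl]-3-(dimethylamino)prop-2-en-1-one | CN(C)/C=C/C(=O)c1c(O)cc(OCc2ccccc2)cc1OCc1ccccc1 | intermediate (not isolated)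
12 | 5,7-bis(benzyloxy)-4H-chromen-4-one | O=c1ccoc2cc(OCc3ccccc3)cc(OCc3ccccc3)c12 | intermediate
13 | [4-(benzyloxy)phenyl]boronic acid | OB(O)c1ccc(OCc2ccccc2)cc1 | starting material
14 | (R)-5,7-bis(benzyloxy)-2-[4-(benzyloxy)phenyl]chroman-4-one | O=C1C[C@H](c2ccc(OCc3ccccc3)cc2)Oc2cc(OCc3ccccc3)cc(OCc3ccccc3)c21 | intermediate
15 | (R)-5,7-bis(benzyloxy)-2-[4-(benzyloxy)phenyl]-4-(trimethylsilyloxy)-2H-chromene | C[Si](C)(C)OC1=C[C@H](c2ccc(OCc3ccccc3)cc2)Oc2cc(OCc3ccccc3)cc(OCc3ccccc3)c21 | intermediate
16 | aldol adduct, (2R,3S) in the flavanone, (2S) in the side chain, carbinol carbon as both epimers | COc1ccc([C@H](Oc2cc(OC)cc(OCc3ccccc3)c2C=O)C(O)[C@@H]2C(=O)c3c(OCc4ccccc4)cc(OCc4ccccc4)cc3O[C@H]2c2ccc(OCc3ccccc3)cc2)cc1 | intermediate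
17 | methanesulfonate of 16 | COc1ccc([C@H](Oc2cc(OC)cc(OCc3ccccc3)c2C=O)C(OS(C)(=O)=O)[C@@H]2C(=O)c3c(OCc4ccccc4)cc(OCc4ccccc4)cc3O[C@H]2c2ccc(OCc3ccccc3)cc2)cc1 | intermediate (not isolated)
18 | (2S,3E)-3-alkylidene flavanone with (2R) side chain; C2'' is unchanged in space and reads S only because C3'' now outranks the aryl group | COc1ccc([C@H](Oc2cc(OC)cc(OCc3ccccc3)c2C=O)/C=C2/C(=O)c3c(OCc4ccccc4)cc(OCc4ccccc4)cc3O[C@H]2c2ccc(OCc3ccccc3)cc2)cc1 | intermediate (key-step precursor)
19 | Breslow enaminol: the formyl carbon of 18 has become C(OH)=C of the N-pentafluorophenyl pyrrolotriazoline | COc1ccc([C@H](Oc2cc(OC)cc(OCc3ccccc3)c2C(O)=C2N(c3c(F)c(F)c(F)c(F)c3F)N=C3CCCN23)/C=C2/C(=O)c3c(OCc4ccccc4)cc(OCc4ccccc4)cc3O[C@H]2c2ccc(OCc3ccccc3)cc2)cc1 | intermediate (not isolated)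
20 | (2R,3S,2''R,3''S)-tetrabenzyl biflavanone | COc1ccc([C@@H]2Oc3cc(OC)cc(OCc4ccccc4)c3C(=O)[C@H]2[C@@H]2C(=O)c3c(OCc4ccccc4)cc(OCc4ccccc4)cc3O[C@H]2c2ccc(OCc3ccccc3)cc2)cc1 | intermediate (key-step product)
21 | CNP0279849.2, (2R,3S,2''R,3''S) | COc1ccc([C@@H]2Oc3cc(OC)cc(O)c3C(=O)[C@H]2[C@@H]2C(=O)c3c(O)cc(O)cc3O[C@H]2c2ccc(O)cc2)cc1 | target

Total step count: 14.
Longest linear sequence: 9 steps (1 → 2 → 3 → 6 → 7 → 8 → 16 → 18 → 20 → 21, that is steps 1, 2, 4, 5, 6, 11, 12, 13, 14).

Steps most likely to fail

Step 13.
- **Slow enaminol formation.** The formyl group sits between two alkoxy groups on an electron-rich ring, so the enaminol may form slowly.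
- **Hindered approach.** The acyl anion has to approach the alkene face that also carries the pseudoaxial C2'' aryl group, so rate and facial selectivity may be poor.
- **Carbene acting as a base.** It may deprotonate C2–H, or ring C of unit 2 may open by β-elimination from the enolate.
- **Fallback: an acyl radical in place of the acyl anion, from 18 back to 20.** Pinnick oxidation (NaClO2, NaH2PO4, 2-methyl-2-butene, t-BuOH/H2O) turns the formyl group into the carboxylic acid F1. PhSeSePh/Bu3P in CH2Cl2 converts it into the Se-phenyl selenoester F2. Slow addition of Bu3SnH with AIBN in benzene at 80 °C generates the aroyl radical. This radical closes ring C of unit 1 by 6-exo-trig addition to C3 under the same allylic-strain control, and the tin hydride reduces the C3'' radical. Brief stirring of the crude product with Et3N lets C3 and C3'' settle in the trans,trans arrangement of 20. The medium is neutral and the nucleophilic radical is less sensitive to crowding.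

Step 11.
- **Loss of configuration at C2.** The α-carbon of the dialdehyde may enolise.
- **Lewis acid problems.** BF3 may be sequestered by the basic aryl formyl group, or it may ionise the p-methoxybenzylic ether.
- **Wrong site.** Some addition may occur at the aryl formyl group.
- **Built-in safeguard.** Unit 2 is enantiopure, so any C2 epimer is a diastereomer and can be removed by chromatography at 16 or 18.
- **Fallback: an internally organised boron aldol in place of external Lewis acid activation, from 14 and 8 back to 16, with step 10 omitted.** Cy2BCl/Et3N in Et2O at −78 °C gives the dicyclohexylboron enolate F3. This covalent, non-basic enolate does not expel the ring aryloxide. The dialdehyde 8 is added at −78 °C and reacts through a closed Zimmerman–Traxler transition state at the aliphatic formyl group. A non-oxidative release with MeOH and silica gel avoids a Dakin-type loss of the aryl formyl group and gives 16.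

Step 4.
- **Erosion of enantiopurity.** Partial ionisation of the p-methoxybenzylic alkoxyphosphonium ion would lower the enantiopurity of C2.
- **Sluggish coupling.** The hydrogen-bonded phenol may couple slowly with a hindered secondary alcohol.
- **Fallback: the C2–O1 bond is made by carbene O–H insertion, from 4 and 3 back to 6, with step 3 omitted.** Condensation of 4 with TsNHNH2 gives the tosylhydrazone F4. Et3N in CH2Cl2 then gives ethyl 2-diazo-2-(4-methoxyphenyl)acetate F5. The known enantioselective insertion of α-aryl-α-diazoacetates into phenol O–H bonds joins F5 to 3. It uses PdCl2(PhCN)2, a chiral spiro-bis(oxazoline) ligand of the antipode that leads to S, and NaB[3,5-(CF3)2C6H3]4 in CHCl3 over 5 Å molecular sieves. No substitution takes place at the stereocentre.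

Further compounds
F1 | step 13 | 2-(benzyloxy)-4-methoxy-6-{(1R,2E)-substituted ethoxy}benzoic acid, the carboxylic acid corresponding to 18 | COc1ccc([C@H](Oc2cc(OC)cc(OCc3ccccc3)c2C(=O)O)/C=C2/C(=O)c3c(OCc4ccccc4)cc(OCc4ccccc4)cc3O[C@H]2c2ccc(OCc3ccccc3)cc2)cc1
F2 | step 13 | Se-phenyl selenoester of F1 | COc1ccc([C@H](Oc2cc(OC)cc(OCc3ccccc3)c2C(=O)[Se]c2ccccc2)/C=C2/C(=O)c3c(OCc4ccccc4)cc(OCc4ccccc4)cc3O[C@H]2c2ccc(OCc3ccccc3)cc2)cc1
F3 | step 11 | dicyclohexylboron enolate of 14 | C1CCCCC1B(C1CCCCC1)OC1=C[C@H](c2ccc(OCc3ccccc3)cc2)Oc2cc(OCc3ccccc3)cc(OCc3ccccc3)c21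
F4 | step 4 | ethyl 2-(4-methoxyphenyl)-2-(2-tosylhydrazinylidene)acetate | CCOC(=O)C(=NNS(=O)(=O)c1ccc(C)cc1)c1ccc(OC)cc1
F5 | step 4 | ethyl 2-diazo-2-(4-methoxyphenyl)acetate | CCOC(=O)C(=[N+]=[N-])c1ccc(OC)cc1
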